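**Retrosynthetic overview**
1. Target acid ⇐ Pd–hydride removal of a phenylsulfonyl group on C11 ⇐ alkylation of a bicyclic allyl-sulfone carbanion with (E)-4-bromo-3-methylbut-2-enoic acid (brings C12–C15 with the E-enoate in place).
2. 4-Methylpent-3-enyl group ⇐ cross-metathesis of a but-3-enyl group, kept monosubstituted so that acid cannot start a cascade at the chain end.
3. Key step: rings A and B form in one cascade (A first, then B) by enantioselective proton-initiated cyclization of an acyclic tetraene sulfone. It starts at an internal (E)-trisubstituted olefin, whose geometry sets the C4 quaternary centre, and ends on the allyl-sulfone olefin with loss of H-9 to give C8=C9.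
4. Acyclic tetraene sulfone ⇐ oxidation of the terminal (E)-methyl group and allylation of farnesyl phenyl sulfone ⇐ (2E,6E)-farnesol.
5. Ring locants are labdane-type: C4 = quaternary C(CH3)(side chain), C5 = ring-fusion CH, C10 = ring-fusion C–CH3, C8=C9 = ring olefin, C11 = CH2 on C9. The target is 4S,5S,10S (= 4aS,5S,8aS in naphthalene numbering): trans-decalin, 4-CH3 and 10-CH3 both β, 4-side chain α.

Assumption: (2E)-4-bromo-3-methylbut-2-enoic acid is bought as the pure E isomer.

**Step 1**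
Reactants: 1 (2E,6E)-farnesol
Product: 3 (2E,6E)-farnesyl phenyl sulfone, via (2E,6E)-farnesyl bromide 2 (not isolated)
Conditions: PBr3 (0.4 equiv), Et2O, −10 °C; crude bromide, PhSO2Na (1.3 equiv), DMF, rt
Reagents that add atoms: sodium benzenesulfinate [Na+].[O-]S(=O)c1ccccc1; phosphorus tribromide BrP(Br)Br (Br of 2 only)
Why: SN2 bromination of the primary allylic alcohol followed by S-alkylation of the sulfinate gives the primary allylic sulfone with both E olefins untouched.

**Step 2**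
Reactants: 3 (2E,6E)-farnesyl phenyl sulfone
Product: 4 (2E,6E,10E)-2,6,10-trimethyl-12-(phenylsulfonyl)dodeca-2,6,10-trien-1-ol
Conditions: SeO2 (0.1 equiv), t-BuOOH (70% aq., 2.5 equiv), salicylic acid (0.1 equiv), CH2Cl2, rt, stop near 50% conversion and recycle 3
Reagents that add atoms: tert-butyl hydroperoxide CC(C)(C)OO (net oxygen source; SeO2 is the catalytic carrier)
Why: Sharpless–Umbreit allylic oxidation (ene reaction then [2,3]-sigmatropic shift) attacks the (E)-methyl group of the terminal trisubstituted olefin, the sulfone-flanked olefin being deactivated, and gives the (E)-allylic alcohol.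

**Step 3**
Reactants: 4 (2E,6E,10E)-2,6,10-trimethyl-12-(phenylsulfonyl)dodeca-2,6,10-trien-1-ol
Product: 6 {[(2E,6E,10E)-3,7,11-trimethylpentadeca-2,6,10,14-tetraen-1-yl]sulfonyl}benzene, via allylic bromide 5 (not isolated)
Conditions: CBr4, PPh3, CH2Cl2, 0 °C; crude 5 added to allylMgBr (1.3 equiv), Li2CuCl4 (3 mol%), THF, −78 → −30 °C
Reagents that add atoms: allylmagnesium bromide C=CC[Mg]Br; carbon tetrabromide BrC(Br)(Br)Br (Br of 5 only)
Why: Appel bromination then copper-catalysed Grignard substitution (SN2 at the primary allylic carbon, olefin geometry kept) outruns deprotonation next to the sulfone at −78 °C and installs the but-3-enyl stand-in for the prenyl olefin.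

**Step 4**
Reactants: 6 {[(2E,6E,10E)-3,7,11-trimethylpentadeca-2,6,10,14-tetraen-1-yl]sulfonyl}benzene
Product: 8 ({[(4aS,5S,8aS)-5-(but-3-en-1-yl)-2,5,8a-trimethyl-3,4,4a,5,6,7,8,8a-octahydronaphthalen-1-yl]methyl}sulfonyl)benzene, via Δ7-olefin isomer 7 (not isolated)
Conditions: (R)-3,3'-dichloro-BINOL·SbCl5 (1:1 complex, 1.0 equiv), CH2Cl2, −78 °C, 8 h; then −40 °C, 1 h; Et3N/MeOH quench; AgNO3–silica chromatography
Reagents that add atoms: none
Why: Proposed new method: a chiral Lewis-acid-assisted Brønsted acid (closest known reaction: enantioselective proton-initiated polyene cyclization of terminal trisubstituted olefins) protonates C3 of the (E)-C3=C4 olefin, the only olefin that is neither electron-poor (allyl sulfone) nor monosubstituted (vinyl) and that has a fully nucleophilic olefin in 1,5-relation to assist, so concerted anti addition through the chair–chair fold closes ring A and then ring B in one cascade; the E geometry puts the butenyl group equatorial (4α) and the methyl axial (4β) on the new quaternary C4, the fold gives the trans fusion (5α-H, 10β-CH3), and the chiral acid selects the olefin face (4S,5S,10S; the (S)-acid is used instead if this non-terminal olefin reverses the sense of induction); the C8 cation first loses H-7 to give 7, and re-protonation by the same acid at −40 °C funnels it to the tetrasubstituted Δ8(9) allyl sulfone 8 (net isomerization, C24H34O2S throughout).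

**Step 5**
Reactants: 8 ({[(4aS,5S,8aS)-5-(but-3-en-1-yl)-2,5,8a-trimethyl-3,4,4a,5,6,7,8,8a-octahydronaphthalen-1-yl]methyl}sulfonyl)benzene
Product: 9 ({[(4aS,5S,8aS)-2,5,8a-trimethyl-5-(4-methylpent-3-en-1-yl)-3,4,4a,5,6,7,8,8a-octahydronaphthalen-1-yl]methyl}sulfonyl)benzene
Conditions: Grubbs II (3 mol%), 2-methyl-2-butene/CH2Cl2 (1:1), 35 °C
Reagents that add atoms: 2-methyl-2-butene CC=C(C)C
Why: Olefin cross-metathesis of the vinyl group with excess 2-methyl-2-butene gives the isopropylidene terminus, the tetrasubstituted ring olefin being inert to the ruthenium carbene.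

**Step 6**
Reactants: 9 ({[(4aS,5S,8aS)-2,5,8a-trimethyl-5-(4-methylpent-3-en-1-yl)-3,4,4a,5,6,7,8,8a-octahydronaphthalen-1-yl]methyl}sulfonyl)benzene; 10 (2E)-4-bromo-3-methylbut-2-enoic acid
Product: 11 (2E)-3-methyl-5-(phenylsulfonyl)-5-[(4aS,5S,8aS)-2,5,8a-trimethyl-5-(4-methylpent-3-en-1-yl)-3,4,4a,5,6,7,8,8a-octahydronaphthalen-1-yl]pent-2-enoic acid (both C5 epimers)
Conditions: 9, n-BuLi (1.05 equiv), THF/HMPA (4:1), −78 °C; then 10 premixed with NaH (1.0 equiv) in THF; −78 → −20 °C; aq. HCl work-up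
Reagents that add atoms: none
Why: Biellmann-type alkylation of the allylic α-sulfonyl carbanion at C11 by SN2 on the primary allylic bromide (its carboxylate is inert to the carbanion) joins the C5 unit with its E geometry kept; the new sulfone-bearing centre forms as both epimers and is removed in step 7.

**Step 7**
Reactants: 11 (2E)-3-methyl-5-(phenylsulfonyl)-5-[(4aS,5S,8aS)-2,5,8a-trimethyl-5-(4-methylpent-3-en-1-yl)-3,4,4a,5,6,7,8,8a-octahydronaphthalen-1-yl]pent-2-enoic acid
Product: 12 (2E)-3-methyl-5-[(4aS,5S,8aS)-2,5,8a-trimethyl-5-(4-methylpent-3-en-1-yl)-3,4,4a,5,6,7,8,8a-octahydronaphthalen-1-yl]pent-2-enoic acid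
Conditions: PdCl2(dppp) (10 mol%), LiBHEt3 (5 equiv), THF, 0 °C → rt; aq. HCl work-up
Reagents that add atoms: none
Why: Palladium-catalysed reductive desulfonylation (ionisation of the allylic C–S bond to a π-allyl complex, hydride delivered to the less hindered C11 terminus) keeps the tetrasubstituted Δ8(9) olefin, and the carboxylate formed by the first equivalent of hydride shields the conjugated acid from reduction.

**Compound list**
1 | (2E,6E)-farnesol | CC(C)=CCC/C(C)=C/CC/C(C)=C/CO | starting material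
2 | (2E,6E)-farnesyl bromide | CC(C)=CCC/C(C)=C/CC/C(C)=C/CBr | intermediate (not isolated)
3 | (2E,6E)-farnesyl phenyl sulfone, {[(2E,6E)-3,7,11-trimethyldodeca-2,6,10-trien-1-yl]sulfonyl}benzene | CC(C)=CCC/C(C)=C/CC/C(C)=C/CS(=O)(=O)c1ccccc1 | intermediate
4 | (2E,6E,10E)-2,6,10-trimethyl-12-(phenylsulfonyl)dodeca-2,6,10-trien-1-ol | OC/C(C)=C/CC/C(C)=C/CC/C(C)=C/CS(=O)(=O)c1ccccc1 | intermediate
5 | {[(2E,6E,10E)-12-bromo-3,7,11-trimethyldodeca-2,6,10-trien-1-yl]sulfonyl}benzene | BrC/C(C)=C/CC/C(C)=C/CC/C(C)=C/CS(=O)(=O)c1ccccc1 | intermediate (not isolated)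
6 | {[(2E,6E,10E)-3,7,11-trimethylpentadeca-2,6,10,14-tetraen-1-yl]sulfonyl}benzene | C=CCC/C(C)=C/CC/C(C)=C/CC/C(C)=C/CS(=O)(=O)c1ccccc1 | intermediate
7 | Δ7 isomer of 8, ({[(1S,4aS,5S,8aS)-5-(but-3-en-1-yl)-2,5,8a-trimethyl-1,4,4a,5,6,7,8,8a-octahydronaphthalen-1-yl]methyl}sulfonyl)benzene (9α-H, 9β-CH2SO2Ph) | C=CCC[C@]1(C)CCC[C@]2(C)[C@@H](CS(=O)(=O)c3ccccc3)C(C)=CC[C@@H]12 | intermediate (not isolated)
8 | ({[(4aS,5S,8aS)-5-(but-3-en-1-yl)-2,5,8a-trimethyl-3,4,4a,5,6,7,8,8a-octahydronaphthalen-1-yl]methyl}sulfonyl)benzene | C=CCC[C@]1(C)CCC[C@]2(C)C(CS(=O)(=O)c3ccccc3)=C(C)CC[C@@H]12 | intermediate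
9 | ({[(4aS,5S,8aS)-2,5,8a-trimethyl-5-(4-methylpent-3-en-1-yl)-3,4,4a,5,6,7,8,8a-octahydronaphthalen-1-yl]methyl}sulfonyl)benzene | CC(C)=CCC[C@]1(C)CCC[C@]2(C)C(CS(=O)(=O)c3ccccc3)=C(C)CC[C@@H]12 | intermediate
10 | (2E)-4-bromo-3-methylbut-2-enoic acid | BrC/C(C)=C/C(=O)O | starting material
11 | (2E)-3-methyl-5-(phenylsulfonyl)-5-[(4aS,5S,8aS)-2,5,8a-trimethyl-5-(4-methylpent-3-en-1-yl)-3,4,4a,5,6,7,8,8a-octahydronaphthalen-1-yl]pent-2-enoic acid (both C5 epimers) | CC(C)=CCC[C@]1(C)CCC[C@]2(C)C(C(C/C(C)=C/C(=O)O)S(=O)(=O)c3ccccc3)=C(C)CC[C@@H]12 | intermediate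
12 | (2E)-3-methyl-5-[(4aS,5S,8aS)-2,5,8a-trimethyl-5-(4-methylpent-3-en-1-yl)-3,4,4a,5,6,7,8,8a-octahydronaphthalen-1-yl]pent-2-enoic acid | CC(C)=CCC[C@]1(C)CCC[C@]2(C)C(CC/C(C)=C/C(=O)O)=C(C)CC[C@@H]12 | target

**Totals**
Total step count: 7. Longest linear sequence: 7 steps (1 → 12); compound 10 is bought.

**Three steps most likely to fail**

Step 4. The risks are low facial selectivity of the chiral acid on a non-terminal olefin, some protonation of the central olefin, and incomplete equilibration to the Δ8(9) olefin. The fallback sets out from 4 and returns at 8. Compound 4 is an allylic alcohol on exactly the olefin that must initiate. Sharpless asymmetric epoxidation (Ti(OiPr)4, L-(+)-diethyl tartrate, t-BuOOH, 4 Å sieves, CH2Cl2, −20 °C) therefore puts a (2S,3S)-oxirane there and nowhere else, giving the epoxy alcohol F1. Triflation (Tf2O, 2,6-lutidine, −78 °C) gives the epoxy triflate F2, and allylMgBr with catalytic Li2CuCl4 displaces the triflate to give the but-3-enyl epoxide F3. MeAlCl2 (CH2Cl2, −78 °C) then opens the oxirane at its tertiary carbon with inversion through the same chair–chair fold. This epoxide-initiated bicyclization, with absolute configuration now fixed by the tartrate and followed by the same brief acid equilibration of the ring olefin, gives the 3β-hydroxy bicyclic sulfone F4. Dess–Martin oxidation gives the 3-ketone F5, TsNHNH2 gives the tosylhydrazone F6, and catecholborane/NaOAc reduction removes the C3 oxygen to give 8.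

Step 7. The risks are slow π-allyl formation at the hindered tetrasubstituted olefin and hydride delivery to the wrong allyl terminus. The fallback sets out from 9 and returns at 12. It removes the sulfone by electron transfer before any reducible conjugated carbonyl exists. Lithiated 9 is alkylated with tert-butyl{[(2E)-4-bromo-3-methylbut-2-en-1-yl]oxy}dimethylsilane to give the sulfonyl silyl ether F7. Na(Hg)/Na2HPO4 in MeOH–THF at −20 °C cleaves the C–S bond to give the silyl ether F8. TBAF gives the allylic alcohol F9, MnO2 gives the enal F10, and Pinnick oxidation (NaClO2, NaH2PO4, 2-methyl-2-butene) gives 12.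

Step 6. The risk is sluggish alkylation of the hindered carbanion next to the tetrasubstituted olefin by a carboxylate-bearing bromide. The fallback sets out from 6 and returns at 11. The C–C bond is made before the rings: the unhindered acyclic carbanion of 6 (n-BuLi, THF/HMPA, −78 °C) is alkylated with the sodium salt of 10 to give the acyclic sulfonyl acid F11. The bicyclization is then run on F11 under the step 4 conditions, where the conjugated acid olefin is too electron-poor to take part, giving the bicyclic but-3-enyl sulfonyl acid F12. Cross-metathesis under the step 5 conditions gives 11.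

**Further compounds**
F1 | step 4 | {(2S,3S)-3-[(3E,7E)-3,7-dimethyl-9-(phenylsulfonyl)nona-3,7-dien-1-yl]-2-methyloxiran-2-yl}methanol | OC[C@]1(C)O[C@H]1CC/C(C)=C/CC/C(C)=C/CS(=O)(=O)c2ccccc2
F2 | step 4 | {(2S,3S)-3-[(3E,7E)-3,7-dimethyl-9-(phenylsulfonyl)nona-3,7-dien-1-yl]-2-methyloxiran-2-yl}methyl trifluoromethanesulfonate | FC(F)(F)S(=O)(=O)OC[C@]1(C)O[C@H]1CC/C(C)=C/CC/C(C)=C/CS(=O)(=O)c2ccccc2
F3 | step 4 | (2S,3S)-2-(but-3-en-1-yl)-3-[(3E,7E)-3,7-dimethyl-9-(phenylsulfonyl)nona-3,7-dien-1-yl]-2-methyloxirane | C=CCC[C@]1(C)O[C@H]1CC/C(C)=C/CC/C(C)=C/CS(=O)(=O)c2ccccc2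
F4 | step 4 | 3β-hydroxy derivative of 8, (1S,2S,4aS,8aR)-1-(but-3-en-1-yl)-1,4a,6-trimethyl-5-[(phenylsulfonyl)methyl]-1,2,3,4,4a,7,8,8a-octahydronaphthalen-2-ol | C=CCC[C@]1(C)[C@@H](O)CC[C@]2(C)C(CS(=O)(=O)c3ccccc3)=C(C)CC[C@@H]12
F5 | step 4 | 3-oxo derivative of 8 (ketone at C3, otherwise as 8) | C=CCC[C@]1(C)C(=O)CC[C@]2(C)C(CS(=O)(=O)c3ccccc3)=C(C)CC[C@@H]12
F6 | step 4 | p-toluenesulfonylhydrazone of F5 | C=CCC[C@]1(C)C(=NNS(=O)(=O)c3ccc(C)cc3)CC[C@]2(C)C(CS(=O)(=O)c4ccccc4)=C(C)CC[C@@H]12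
F7 | step 7 | tert-butyldimethylsilyl ether of (2E)-3-methyl-5-(phenylsulfonyl)-5-[(4aS,5S,8aS)-2,5,8a-trimethyl-5-(4-methylpent-3-en-1-yl)-3,4,4a,5,6,7,8,8a-octahydronaphthalen-1-yl]pent-2-en-1-ol | CC(C)=CCC[C@]1(C)CCC[C@]2(C)C(C(C/C(C)=C/CO[Si](C)(C)C(C)(C)C)S(=O)(=O)c3ccccc3)=C(C)CC[C@@H]12
F8 | step 7 | tert-butyldimethylsilyl ether of (2E)-3-methyl-5-[(4aS,5S,8aS)-2,5,8a-trimethyl-5-(4-methylpent-3-en-1-yl)-3,4,4a,5,6,7,8,8a-octahydronaphthalen-1-yl]pent-2-en-1-ol | CC(C)=CCC[C@]1(C)CCC[C@]2(C)C(CC/C(C)=C/CO[Si](C)(C)C(C)(C)C)=C(C)CC[C@@H]12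
F9 | step 7 | (2E)-3-methyl-5-[(4aS,5S,8aS)-2,5,8a-trimethyl-5-(4-methylpent-3-en-1-yl)-3,4,4a,5,6,7,8,8a-octahydronaphthalen-1-yl]pent-2-en-1-ol | CC(C)=CCC[C@]1(C)CCC[C@]2(C)C(CC/C(C)=C/CO)=C(C)CC[C@@H]12
F10 | step 7 | (2E)-3-methyl-5-[(4aS,5S,8aS)-2,5,8a-trimethyl-5-(4-methylpent-3-en-1-yl)-3,4,4a,5,6,7,8,8a-octahydronaphthalen-1-yl]pent-2-enal | CC(C)=CCC[C@]1(C)CCC[C@]2(C)C(CC/C(C)=C/C=O)=C(C)CC[C@@H]12
F11 | step 6 | (2E,6E,10E,14E)-3,7,11,15-tetramethyl-5-(phenylsulfonyl)nonadeca-2,6,10,14,18-pentaenoic acid (racemic at C5) | C=CCC/C(C)=C/CC/C(C)=C/CC/C(C)=C/C(C/C(C)=C/C(=O)O)S(=O)(=O)c1ccccc1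
F12 | step 6 | (2E)-5-[(4aS,5S,8aS)-5-(but-3-en-1-yl)-2,5,8a-trimethyl-3,4,4a,5,6,7,8,8a-octahydronaphthalen-1-yl]-3-methyl-5-(phenylsulfonyl)pent-2-enoic acid (both C5 epimers) | C=CCC[C@]1(C)CCC[C@]2(C)C(C(C/C(C)=C/C(=O)O)S(=O)(=O)c3ccccc3)=C(C)CC[C@@H]12
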